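**Retrosynthetic overview**
1. Target 9 ⇐ tribenzyl ether 8 by global O-debenzylation (last step).
2. 8 ⇐ key C–O disconnection of the diaryl ether at C8–O: a flavon-8-yl cation equivalent (an aryl-λ3-iodane grown directly on the C8–H of 2) plus the 4′-phenoxide of 4.
3. 2 ⇐ acacetin 1 (5,7-di-O-benzylation); 4 ⇐ apigenin 3 (7-O-monobenzylation).
4. Rings: none is built. Both chromone ring systems come intact from 1 and 3, and the ether bridge is the only skeletal bond made.

Assumption 1: the target has no stereocentre and no configurationally stable axis, so "single enantiomer" means the one achiral compound drawn.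
Assumption 2: the hypervalent iodine reagent 5 is taken as a purchasable reagent; if it is not stocked, it is one peracid oxidation from commercial 2-iodo-1,3,5-trimethoxybenzene.

**Step 1**
Reactants: 1 acacetin (5,7-dihydroxy-2-(4-methoxyphenyl)-4H-chromen-4-one)
Product: 2 5,7-bis(benzyloxy)-2-(4-methoxyphenyl)-4H-chromen-4-one
Conditions: BnBr (3 equiv), K2CO3 (4 equiv), DMF, 80 °C, 12 h
Reagents that add atoms: benzyl bromide, BrCc1ccccc1
Why: Williamson ether synthesis; hot DMF with excess carbonate also alkylates the hydrogen-bonded 5-OH, and no other OH is present because the 4′-oxygen is already methylated.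

**Step 2**
Reactants: 3 apigenin (5,7-dihydroxy-2-(4-hydroxyphenyl)-4H-chromen-4-one)
Product: 4 7-(benzyloxy)-5-hydroxy-2-(4-hydroxyphenyl)-4H-chromen-4-one
Conditions: BnBr (1.05 equiv), K2CO3 (1.05 equiv), DMF, 0 °C → rt
Reagents that add atoms: benzyl bromide, BrCc1ccccc1
Why: base-limited Williamson etherification; the 7-OH (a vinylogous carboxylic acid para to C4=O) is the most acidic and is alkylated first, the 5-OH is held in the hydrogen bond to C4=O, and the 4′-OH is less acidic.

**Step 3**
Reactants: 2 5,7-bis(benzyloxy)-2-(4-methoxyphenyl)-4H-chromen-4-one; 4 7-(benzyloxy)-5-hydroxy-2-(4-hydroxyphenyl)-4H-chromen-4-one; 5 (2,4,6-trimethoxyphenyl)-λ3-iodanediyl diacetate, TMP–I(OAc)2; 6 p-toluenesulfonic acid monohydrate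
Product: 8 5,7-bis(benzyloxy)-8-{4-[7-(benzyloxy)-5-hydroxy-4-oxo-4H-chromen-2-yl]phenoxy}-2-(4-methoxyphenyl)-4H-chromen-4-one, via flavon-8-yl(2,4,6-trimethoxyphenyl)iodonium tosylate 7 (not isolated)
Conditions: 5 (1.0 equiv) + 6 (1.0 equiv), HFIP/CH2Cl2 1:1, 0 °C, 15 min; add 2 (1.1 equiv), 0 °C → rt, 2 h; evaporate; then 4 (1.0 equiv), K2CO3 (1.5 equiv), MeCN, 70 °C
Reagents that add atoms: none
Why: Proposed new method: a one-pot dehydrogenative C8–H aryloxylation through an aryl-λ3-iodane. Reagent 5 and TsOH give the Koser-type electrophile TMP–I(OH)OTs, which in ionising HFIP substitutes 2 at C8 to give iodonium salt 7; C8 is para to 5-OBn and ortho to 7-OBn, is the site halogen electrophiles take in 5,7-dialkoxyflavones, and is less shielded than C6, which sits between two benzyloxy groups. The 4′-phenoxide of 4 (its 5-OH stays chelated and unreactive) then exchanges onto iodine and undergoes ligand coupling (ipso attack with reductive elimination of TMP–I) at the flavonyl carbon. Flavonyl transfer is expected because both aryl ligands are 2,6-dioxygenated, so ortho effects cancel, while the flavonyl ring is the less electron-rich one (ring carbonyl; O1 and the 5-/7-oxygens conjugated into the pyranone); neither ligand has an ortho hydrogen, so no aryne path exists. The closest known reaction types are SEAr formation of diaryliodonium salts from [hydroxy(tosyloxy)iodo]arenes in fluoroalcohols and metal-free O-arylation of phenols with aryl(2,4,6-trimethoxyphenyl)iodonium salts; neither has been shown with the TMP group delivered by the iodane or with transfer of a hindered chromon-8-yl group.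

**Step 4**
Reactants: 8 5,7-bis(benzyloxy)-8-{4-[7-(benzyloxy)-5-hydroxy-4-oxo-4H-chromen-2-yl]phenoxy}-2-(4-methoxyphenyl)-4H-chromen-4-one
Product: 9 5,7-dihydroxy-8-[4-(5,7-dihydroxy-4-oxo-4H-chromen-2-yl)phenoxy]-2-(4-methoxyphenyl)-4H-chromen-4-one (target)
Conditions: H2 (1 atm), 10% Pd/C, THF/MeOH 1:1, rt
Reagents that add atoms: none
Why: catalytic hydrogenolysis of the three aryl benzyl ethers; the aryl methyl ether, the diaryl ether and the chromone C2=C3 (a vinylogous ester that hydrogenates slowly) are untouched at 1 atm and rt.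

**Compound list**
1 | acacetin, 5,7-dihydroxy-2-(4-methoxyphenyl)-4H-chromen-4-one | COc1ccc(-c2cc(=O)c3c(O)cc(O)cc3o2)cc1 | starting material
2 | 5,7-bis(benzyloxy)-2-(4-methoxyphenyl)-4H-chromen-4-one | COc1ccc(-c2cc(=O)c3c(OCc4ccccc4)cc(OCc4ccccc4)cc3o2)cc1 | intermediate
3 | apigenin, 5,7-dihydroxy-2-(4-hydroxyphenyl)-4H-chromen-4-one | O=c1cc(-c2ccc(O)cc2)oc2cc(O)cc(O)c12 | starting material
4 | 7-(benzyloxy)-5-hydroxy-2-(4-hydroxyphenyl)-4H-chromen-4-one | O=c1cc(-c2ccc(O)cc2)oc2cc(OCc3ccccc3)cc(O)c12 | intermediate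
5 | (2,4,6-trimethoxyphenyl)-λ3-iodanediyl diacetate, TMP–I(OAc)2 | COc1cc(OC)c(I(OC(C)=O)OC(C)=O)c(OC)c1 | starting material (reagent)
6 | p-toluenesulfonic acid monohydrate | Cc1ccc(S(=O)(=O)O)cc1.O | starting material (reagent)
7 | [5,7-bis(benzyloxy)-2-(4-methoxyphenyl)-4-oxo-4H-chromen-8-yl](2,4,6-trimethoxyphenyl)iodonium p-toluenesulfonate | COc1ccc(-c2cc(=O)c3c(OCc4ccccc4)cc(OCc4ccccc4)c([I+]c4c(OC)cc(OC)cc4OC)c3o2)cc1.Cc1ccc(S(=O)(=O)[O-])cc1 | intermediate (not isolated)
8 | 5,7-bis(benzyloxy)-8-{4-[7-(benzyloxy)-5-hydroxy-4-oxo-4H-chromen-2-yl]phenoxy}-2-(4-methoxyphenyl)-4H-chromen-4-one | COc1ccc(-c2cc(=O)c3c(OCc4ccccc4)cc(OCc4ccccc4)c(Oc4ccc(-c5cc(=O)c6c(O)cc(OCc7ccccc7)cc6o5)cc4)c3o2)cc1 | intermediate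
9 | 5,7-dihydroxy-8-[4-(5,7-dihydroxy-4-oxo-4H-chromen-2-yl)phenoxy]-2-(4-methoxyphenyl)-4H-chromen-4-one | COc1ccc(-c2cc(=O)c3c(O)cc(O)c(Oc4ccc(-c5cc(=O)c6c(O)cc(O)cc6o5)cc4)c3o2)cc1 | target

**Step count**
Total: 4 steps (convergent). Longest linear sequence: 3 steps (steps 1, 3, 4).

**Three steps most likely to fail**

Step 3 (the proposed new C–H aryloxylation). The risks are sluggish formation of the hindered iodonium salt, loss of the acid-labile 5-O-benzyl group, and competing transfer of the trimethoxyphenyl group to the phenoxide. The fallback uses known chemistry, sets out from 2 and comes back at 8, and costs one extra step. Compound 2 is iodinated at C8 by electrophilic aromatic substitution (NIS, DMF, 60 °C) to give 5,7-bis(benzyloxy)-8-iodo-2-(4-methoxyphenyl)-4H-chromen-4-one F1. F1 is then joined to 4 by a copper-catalysed Ullmann diaryl ether coupling (CuI, picolinic acid, K3PO4, DMSO, 90 °C), which gives 8.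

Step 2 (mono-benzylation of apigenin). The risk is a mixture with the 4′-O-benzyl and 7,4′-di-O-benzyl ethers. The fallback replaces selective alkylation by selective deacylation, sets out from 3 and comes back at 4. Apigenin is peracetylated (Ac2O, pyridine) to 4-(5,7-diacetoxy-4-oxo-4H-chromen-2-yl)phenyl acetate F2. The most activated 7-O-acetyl group is removed selectively (PhSH, imidazole, NMP, 0 °C) to give 4-(5-acetoxy-7-hydroxy-4-oxo-4H-chromen-2-yl)phenyl acetate F3. The single free 7-OH is benzylated under neutral Mitsunobu conditions (BnOH, PPh3, DIAD, THF) to give 4-[5-acetoxy-7-(benzyloxy)-4-oxo-4H-chromen-2-yl]phenyl acetate F4. Methanolysis (K2CO3, MeOH) removes both acetates and gives 4.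

Step 4 (global hydrogenolysis). The risks are poor solubility of 8, incomplete cleavage, and partial reduction of a chromone C2=C3 bond. The fallback leaves reductive cleavage for Lewis-acid dealkylation, sets out from 8 and comes back at 9: BCl3 with pentamethylbenzene as benzyl-cation scavenger, CH2Cl2, −78 °C → 0 °C. The unchelated 4′-methyl ether survives these conditions. This fallback makes no new compound (F0).

**Further compounds**
F1 | step 3 | 5,7-bis(benzyloxy)-8-iodo-2-(4-methoxyphenyl)-4H-chromen-4-one | COc1ccc(-c2cc(=O)c3c(OCc4ccccc4)cc(OCc4ccccc4)c(I)c3o2)cc1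
F2 | step 2 | 4-(5,7-diacetoxy-4-oxo-4H-chromen-2-yl)phenyl acetate | CC(=O)Oc1ccc(-c2cc(=O)c3c(OC(C)=O)cc(OC(C)=O)cc3o2)cc1
F3 | step 2 | 4-(5-acetoxy-7-hydroxy-4-oxo-4H-chromen-2-yl)phenyl acetate | CC(=O)Oc1ccc(-c2cc(=O)c3c(OC(C)=O)cc(O)cc3o2)cc1
F4 | step 2 | 4-[5-acetoxy-7-(benzyloxy)-4-oxo-4H-chromen-2-yl]phenyl acetate | CC(=O)Oc1ccc(-c2cc(=O)c3c(OC(C)=O)cc(OCc4ccccc4)cc3o2)cc1
F0 | step 4 | none | none
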